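The plan cuts ring A and ring B open together: C3–C4 and C5–C10 are disconnected, turning the decalin into an open-chain undeca-2,8,10-trienoate. The feature exploited is that C5 of ring A sits between two quaternary carbons, C4 (methyl and ester) and C10 (angular methyl): C4/C5 becomes an (E)-2-methylenoate dienophile and C10/C1/C2/C3 a diene, joined through the ring B carbons C6 to C9. One intramolecular Diels–Alder reaction then closes both rings and sets C4, C5 and C10 under control of the C6 silyl ether. The precursor carries that silyl ether, a C8 dioxolane and a C9 dioxolanylmethyl arm; the dienyl side chain, C17 methylene and acetate are added afterwards.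

Key step: step 10

Numbering: labdane numbers (C1 to C20) are used for positions throughout; C18 is the ester carbon and C19 the methyl group on C4.
Assumption: in step 7 the (−)-enantiomer of Ipc2BCl is taken to steer a methyl ketone borinate to the Re face of the aldehyde; were the sense opposite, the (+)-reagent would be used with nothing else changed.
Remark: both masked carbonyls are dioxolanes, so ketalisation at C8 cannot scramble the arm acetal, and the cycloaddition is run without Lewis acid because aluminium chlorides would open both acetals.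
Remark: triene 16 is (6R,9S) and octalin 17 is (4S,5S,6R,9S,10R); these map onto (4S,5S,6R,9R,10S) of the target, the change at C9 and C10 being a change of CIP priorities only.

Step 1
Reactants: 1 acrolein; 2 2-(triphenylphosphoranylidene)propanal
Product: 3 (2E)-2-methylpenta-2,4-dienal
Conditions: CH2Cl2, 0 °C to rt
Reagents that add atoms: none
Why: Wittig olefination with a formyl-stabilised ylide is (E)-selective, so the future C10=C1 bond is formed with C9 (the CHO carbon) trans to the vinyl group and C20 on the inside of the diene.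

Step 2
Reactants: 3 (2E)-2-methylpenta-2,4-dienal; 4 (triphenylphosphoranylidene)acetaldehyde
Product: 5 (2E,4E)-4-methylhepta-2,4,6-trienal
Conditions: PhMe, 80 °C
Reagents that add atoms: none
Why: A second Wittig reaction with a formyl-stabilised ylide adds C11 and C12 as an (E)-enal, and the use of one equivalent of ylide limits further homologation of the trienal.

Step 3
Reactants: 5 (2E,4E)-4-methylhepta-2,4,6-trienal; 6 nitroethane
Product: 7 (3S,4E)-4-methyl-3-(1-nitroethyl)hepta-4,6-dienal (both epimers at the nitro-bearing carbon)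
Conditions: (S)-α,α-diphenyl-2-pyrrolidinemethanol trimethylsilyl ether (10 mol%), PhCO2H (20 mol%), MeOH, rt
Reagents that add atoms: none
Why: In this iminium-catalysed Michael addition of a nitroalkane to an enal the catalyst forms the (E)-iminium ion of 5, whose β-carbon C9 is attacked by the nitronate from the face opposite the diphenyl(silyloxy)methyl group, which should set (9S), while the nitro-bearing carbon (the later C8 carbonyl) is left as a mixture.

Step 4
Reactants: 7 (3S,4E)-4-methyl-3-(1-nitroethyl)hepta-4,6-dienal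
Product: 8 2-[(2S,3E)-3-methyl-2-(1-nitroethyl)hexa-3,5-dien-1-yl]-1,3-dioxolane
Conditions: HOCH2CH2OH, pyridinium p-toluenesulfonate (cat.), PhH, reflux (Dean–Stark trap)
Reagents that add atoms: ethylene glycol, OCCO
Why: Acid-catalysed acetalisation with azeotropic removal of water masks the C12 aldehyde as a dioxolane without touching the nitro group, the diene or C9.

Step 5
Reactants: 8 2-[(2S,3E)-3-methyl-2-(1-nitroethyl)hexa-3,5-dien-1-yl]-1,3-dioxolane
Product: 10 (3S,4E)-3-(1,3-dioxolan-2-ylmethyl)-4-methylhepta-4,6-dien-2-one, via sodium nitronate 9 (not isolated)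
Conditions: NaOMe, MeOH, 0 °C; then aq. TiCl3, NH4OAc (pH 5 to 6), rt
Reagents that add atoms: water, O
Why: In this reductive Nef reaction the nitronate is reduced by TiCl3 to the imine and hydrolysed in the acetate buffer to the C8 methyl ketone, at a pH at which the dioxolane and the C9 stereocentre should persist.

Step 6
Reactants: 11 methyl tiglate
Product: 12 methyl (2E)-2-methyl-4-oxobut-2-enoate
Conditions: SeO2, 1,4-dioxane, reflux
Reagents that add atoms: selenium dioxide, O=[Se]=O
Why: Riley allylic oxidation (ene reaction, [2,3]-shift, further oxidation) attacks the γ-methyl group trans to the ester and gives the (E)-aldehyde ester that supplies the ester carbon, C4 with its methyl group, C5 and C6.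

Step 7
Reactants: 10 (3S,4E)-3-(1,3-dioxolan-2-ylmethyl)-4-methylhepta-4,6-dien-2-one; 12 methyl (2E)-2-methyl-4-oxobut-2-enoate
Product: 14 methyl (2E,4R,7S,8E)-7-(1,3-dioxolan-2-ylmethyl)-4-hydroxy-2,8-dimethyl-6-oxoundeca-2,8,10-trienoate, via enol borinate 13 (not isolated)
Conditions: (−)-Ipc2BCl, Et3N, Et2O, 0 °C; then 12, −78 to −20 °C; then H2O2, MeOH, pH 7 buffer, 0 °C
Reagents that add atoms: none
Why: The diisopinocampheylboron aldol reaction enolises the methyl ketone kinetically at C7 and the chiral borinate adds to the Re face of the aldehyde (reagent control) to set (6R); because 10 is a single enantiomer, the minor C6 epimer is a diastereomer and should be removable by chromatography.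

Step 8
Reactants: 14 methyl (2E,4R,7S,8E)-7-(1,3-dioxolan-2-ylmethyl)-4-hydroxy-2,8-dimethyl-6-oxoundeca-2,8,10-trienoate
Product: 15 methyl (2E,4R,7S,8E)-4-[(tert-butyldimethylsilyl)oxy]-7-(1,3-dioxolan-2-ylmethyl)-2,8-dimethyl-6-oxoundeca-2,8,10-trienoate
Conditions: TBSOTf, 2,6-lutidine, CH2Cl2, −78 °C
Reagents that add atoms: tert-butyldimethylsilyl triflate, CC(C)(C)[Si](C)(C)OS(=O)(=O)C(F)(F)F
Why: Silylation with the silyl triflate and a hindered pyridine base at low temperature protects the β-hydroxy ketone without retro-aldol cleavage or β-elimination.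

Step 9
Reactants: 15 methyl (2E,4R,7S,8E)-4-[(tert-butyldimethylsilyl)oxy]-7-(1,3-dioxolan-2-ylmethyl)-2,8-dimethyl-6-oxoundeca-2,8,10-trienoate
Product: 16 triene: methyl (2E,4R)-4-[(tert-butyldimethylsilyl)oxy]-5-{2-[(2S,3E)-1-(1,3-dioxolan-2-yl)-3-methylhexa-3,5-dien-2-yl]-1,3-dioxolan-2-yl}-2-methylpent-2-enoate (the C8 ethylene ketal of 15; 6R,9S)
Conditions: (Me3SiOCH2)2, trimethylsilyl triflate (10 mol%), CH2Cl2, −78 to −30 °C; pyridine quench
Reagents that add atoms: 1,2-bis(trimethylsilyloxy)ethane, C[Si](C)(C)OCCO[Si](C)(C)C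
Why: Ketalisation with the bis-silyl ether of ethylene glycol under catalytic trimethylsilyl triflate runs aprotic and cold, conditions under which β,γ-unsaturated ketones are ketalised without alkene migration, silyl ethers survive and the arm dioxolane can only exchange with itself.

Step 10
Reactants: 16 triene (6R,9S)
Product: 17 methyl (4S,5S,6R,9S,10R)-6-[(tert-butyldimethylsilyl)oxy]-8,8:12,12-bis(ethylenedioxy)-13,14,15,16,17-pentanorlabd-1-en-18-oate (trans-fused octalin, C1=C2 alkene)
Conditions: PhMe (5 mM), 2,6-di-tert-butyl-4-methylphenol, 170 °C, sealed silylated glass tube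
Reagents that add atoms: none
Why: The reaction is a concerted, asynchronous thermal [4+2] cycloaddition in which the enoate C4=C5 adds suprafacially across the diene C10=C1–C2=C3, forming C3–C4 and C5–C10; the closest known reaction type is the thermal intramolecular Diels–Alder reaction of terminally activated deca-2,7,9-trienoates to trans-fused octalins, including dienes whose methyl-bearing terminus becomes an angular methyl group. Ring A closes as the six-membered ring of the cycloaddition itself, and ring B closes through the four-atom tether C6–C9, which folds as a chair in the anti transition state with the ester endo. C4 follows from the (E)-enoate geometry (ester cis to H5 and therefore equatorial, methyl axial), and the trans relation of H5 and C20 at C5 and C10 follows from the endo-ester chair geometry together with the (E)-diene, which carries C20 on the inside. The absolute sense of all three new centres is set by C6: 1,3-allylic strain between the C4 methyl group and the C6 substituents keeps H6 in the enoate plane, so the diene approaches anti to the silyloxy group, which ends equatorial and cis to H5, and the (9S) arm is equatorial in the same chair, so C6 and C9 act in the same direction. The selectivities needed are trans fusion and one π-face, secured by the endo ester, the chair tether with its C8 dioxolane and the C6 rotamer control. Thermal, acid-free conditions are chosen because aluminium Lewis acids would ionise the two dioxolanes.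

Step 11
Reactants: 17 octalin
Product: 18 methyl (4S,5S,6R,9S,10R)-6-[(tert-butyldimethylsilyl)oxy]-8,8:12,12-bis(ethylenedioxy)-13,14,15,16,17-pentanorlabdan-18-oate
Conditions: H2 (1 atm), Pd/C (10% Pd on carbon), EtOAc, rt
Reagents that add atoms: none
Why: Heterogeneous catalytic hydrogenation saturates the only alkene, the cis-disubstituted C1=C2 bond, and nothing else in 17 is reducible or hydrogenolysable under these conditions.

Step 12
Reactants: 18 decalin bis-dioxolane
Product: 19 methyl (4S,5S,6R,9S,10R)-6-[(tert-butyldimethylsilyl)oxy]-8,12-dioxo-13,14,15,16,17-pentanorlabdan-18-oate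
Conditions: TsOH·H2O (cat.), acetone/H2O (10:1), 40 °C
Reagents that add atoms: water, O
Why: Acid-catalysed acetal hydrolysis frees the C12 aldehyde and the C8 ketone while the hindered secondary silyl ether stays, and since C9 is now α to the C8 carbonyl any C9 epimer formed earlier equilibrates to the equatorial arm that 19 already has.

Step 13
Reactants: 19 keto aldehyde; 2 2-(triphenylphosphoranylidene)propanal
Product: 20 methyl (4S,5S,6R,9S,10R,12E)-6-[(tert-butyldimethylsilyl)oxy]-8,14-dioxo-15,17-dinorlabd-12-en-18-oate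
Conditions: PhMe, 80 °C
Reagents that add atoms: none
Why: The formyl-stabilised ylide of this Wittig reaction reacts with the aldehyde only, not with the hindered C8 ketone, and gives the (E)-configured C12=C13 bond with C16 in place.

Step 14
Reactants: 20 enal ketone; 21 methyltriphenylphosphonium bromide
Product: 23 methyl (4S,5S,6R,9R,10S)-6-[(tert-butyldimethylsilyl)oxy]labda-8(17),12E,14-trien-18-oate, via dienyl ketone 22 (not isolated)
Conditions: 21, KOtBu, THF, 0 °C; then 20, 0 to 50 °C
Reagents that add atoms: none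
Why: Wittig methylenation with an excess of the non-stabilised ylide converts the C14 aldehyde rapidly and the hindered C8 ketone on warming, giving the terminal diene and the C8=C17 methylene, while C9 keeps the equatorial arm, which is also the thermodynamic epimer.

Step 15
Reactants: 23 silyl ether
Product: 24 methyl (4S,5S,6R,9R,10S)-6-hydroxylabda-8(17),12E,14-trien-18-oate
Conditions: HF·pyridine, pyridine, THF, 0 °C to rt
Reagents that add atoms: none
Why: Fluoride-induced desilylation with buffered HF·pyridine avoids a free alkoxide, which could attack the neighbouring C4 ester, and leaves the diene, the methylene group and the ester intact.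

Step 16
Reactants: 24 alcohol
Product: 25 methyl (4S,5S,6R,9R,10S)-6-acetoxylabda-8(17),12E,14-trien-18-oate (CNP0212193.1)
Conditions: Ac2O, 4-(dimethylamino)pyridine (cat.), pyridine, rt
Reagents that add atoms: acetic anhydride, CC(=O)OC(C)=O
Why: Acylation with acetic anhydride under nucleophilic catalysis acetylates the hindered equatorial C6 alcohol with retention and completes the target.

Compound list
1 | acrolein | C=CC=O | starting material
2 | 2-(triphenylphosphoranylidene)propanal | CC(C=O)=P(c1ccccc1)(c1ccccc1)c1ccccc1 | starting material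
3 | (2E)-2-methylpenta-2,4-dienal | O=C/C(C)=C/C=C | intermediate
4 | (triphenylphosphoranylidene)acetaldehyde | O=CC=P(c1ccccc1)(c1ccccc1)c1ccccc1 | starting material
5 | (2E,4E)-4-methylhepta-2,4,6-trienal | O=C/C=C/C(C)=C/C=C | intermediate
6 | nitroethane | CC[N+](=O)[O-] | starting material
7 | (3S,4E)-4-methyl-3-(1-nitroethyl)hepta-4,6-dienal, both epimers at the nitro-bearing carbon | CC([N+](=O)[O-])[C@@H](CC=O)/C(C)=C/C=C | intermediate
8 | 2-[(2S,3E)-3-methyl-2-(1-nitroethyl)hexa-3,5-dien-1-yl]-1,3-dioxolane | CC([N+](=O)[O-])[C@@H](CC1OCCO1)/C(C)=C/C=C | intermediate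
9 | sodium nitronate of 8 | CC(=[N+]([O-])[O-])[C@@H](CC1OCCO1)/C(C)=C/C=C.[Na+] | intermediate
10 | (3S,4E)-3-(1,3-dioxolan-2-ylmethyl)-4-methylhepta-4,6-dien-2-one | CC(=O)[C@@H](CC1OCCO1)/C(C)=C/C=C | intermediate
11 | methyl tiglate | C/C=C(\C)C(=O)OC | starting material
12 | methyl (2E)-2-methyl-4-oxobut-2-enoate | COC(=O)/C(C)=C/C=O | intermediate
13 | enol diisopinocampheylborinate of 10 (enolised at C7) | C=C(OB([C@@H]1C[C@@H]2C[C@H]([C@H]1C)C2(C)C)[C@@H]3C[C@@H]4C[C@H]([C@H]3C)C4(C)C)[C@@H](CC5OCCO5)/C(C)=C/C=C | intermediate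
14 | methyl (2E,4R,7S,8E)-7-(1,3-dioxolan-2-ylmethyl)-4-hydroxy-2,8-dimethyl-6-oxoundeca-2,8,10-trienoate | COC(=O)/C(C)=C/[C@H](O)CC(=O)[C@@H](CC1OCCO1)/C(C)=C/C=C | intermediate
15 | methyl (2E,4R,7S,8E)-4-[(tert-butyldimethylsilyl)oxy]-7-(1,3-dioxolan-2-ylmethyl)-2,8-dimethyl-6-oxoundeca-2,8,10-trienoate | COC(=O)/C(C)=C/[C@H](O[Si](C)(C)C(C)(C)C)CC(=O)[C@@H](CC1OCCO1)/C(C)=C/C=C | intermediate
16 | triene (6R,9S): methyl (2E,4R)-4-[(tert-butyldimethylsilyl)oxy]-5-{2-[(2S,3E)-1-(1,3-dioxolan-2-yl)-3-methylhexa-3,5-dien-2-yl]-1,3-dioxolan-2-yl}-2-methylpent-2-enoate | COC(=O)/C(C)=C/[C@H](O[Si](C)(C)C(C)(C)C)CC1(OCCO1)[C@@H](CC2OCCO2)/C(C)=C/C=C | intermediate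
17 | octalin: methyl (4S,5S,6R,9S,10R)-6-[(tert-butyldimethylsilyl)oxy]-8,8:12,12-bis(ethylenedioxy)-13,14,15,16,17-pentanorlabd-1-en-18-oate (trans ring fusion, ester and silyloxy group equatorial, arm equatorial) | C1COC(O1)C[C@@H]2C3(OCCO3)C[C@@H](O[Si](C)(C)C(C)(C)C)[C@H]4[C@@]2(C)C=CC[C@]4(C)C(=O)OC | intermediate
18 | methyl (4S,5S,6R,9S,10R)-6-[(tert-butyldimethylsilyl)oxy]-8,8:12,12-bis(ethylenedioxy)-13,14,15,16,17-pentanorlabdan-18-oate | C1COC(O1)C[C@@H]2C3(OCCO3)C[C@@H](O[Si](C)(C)C(C)(C)C)[C@H]4[C@@]2(C)CCC[C@]4(C)C(=O)OC | intermediate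
19 | methyl (4S,5S,6R,9S,10R)-6-[(tert-butyldimethylsilyl)oxy]-8,12-dioxo-13,14,15,16,17-pentanorlabdan-18-oate | O=CC[C@@H]1C(=O)C[C@@H](O[Si](C)(C)C(C)(C)C)[C@H]2[C@@]1(C)CCC[C@]2(C)C(=O)OC | intermediate
20 | methyl (4S,5S,6R,9S,10R,12E)-6-[(tert-butyldimethylsilyl)oxy]-8,14-dioxo-15,17-dinorlabd-12-en-18-oate | O=C/C(C)=C/C[C@@H]1C(=O)C[C@@H](O[Si](C)(C)C(C)(C)C)[C@H]2[C@@]1(C)CCC[C@]2(C)C(=O)OC | intermediate
21 | methyltriphenylphosphonium bromide | C[P+](c1ccccc1)(c1ccccc1)c1ccccc1.[Br-] | starting material
22 | methyl (4S,5S,6R,9S,10R)-6-[(tert-butyldimethylsilyl)oxy]-8-oxo-17-norlabda-12E,14-dien-18-oate | C=C/C(C)=C/C[C@@H]1C(=O)C[C@@H](O[Si](C)(C)C(C)(C)C)[C@H]2[C@@]1(C)CCC[C@]2(C)C(=O)OC | intermediate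
23 | methyl (4S,5S,6R,9R,10S)-6-[(tert-butyldimethylsilyl)oxy]labda-8(17),12E,14-trien-18-oate | C=C/C(C)=C/C[C@@H]1C(=C)C[C@@H](O[Si](C)(C)C(C)(C)C)[C@H]2[C@@]1(C)CCC[C@]2(C)C(=O)OC | intermediate
24 | methyl (4S,5S,6R,9R,10S)-6-hydroxylabda-8(17),12E,14-trien-18-oate | C=C/C(C)=C/C[C@@H]1C(=C)C[C@@H](O)[C@H]2[C@@]1(C)CCC[C@]2(C)C(=O)OC | intermediate
25 | methyl (4S,5S,6R,9R,10S)-6-acetoxylabda-8(17),12E,14-trien-18-oate (ester equatorial on C4) | C=C/C(C)=C/C[C@@H]1C(=C)C[C@@H](OC(C)=O)[C@H]2[C@@]1(C)CCC[C@]2(C)C(=O)OC | target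

Total step count: 16 steps.
Longest linear sequence: 15 steps (steps 1 to 5 and 7 to 16, from acrolein); step 6 is a one-step side branch.

Steps most likely to fail

Step 10 (cycloaddition). What may go wrong: a [1,5]-hydrogen shift from the inside methyl group C20 to C3 can consume the diene before the trisubstituted enoate adds, and cis-fused cyclisation can compete. The fallback makes the dienophile more electrophilic instead of forcing the ester. Setting out from 16, i-Bu2AlH (CH2Cl2, −78 °C) reduces the ester to the allylic alcohol F1 and MnO2 oxidises it to the enal F2. F2 should cyclise through the same endo, anti transition state at a markedly lower temperature to the aldehyde F3. NaClO2 (NaH2PO4, 2-methyl-2-butene) oxidises F3 to the acid F4, and trimethylsilyldiazomethane in MeOH/PhMe comes back to the route at 17.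

Step 3 (conjugate addition). What may go wrong: the nitronate can attack C1 or C3 of the trienyl iminium ion (1,6- or 1,8-addition) instead of C9, or add with poor facial selectivity. The fallback reverses the polarity so that only 1,4-addition leads to a stabilised nitronate. Setting out from 3, nitroaldol (Henry) condensation with 6 (n-BuNH2 cat., AcOH, PhMe, reflux with removal of water) gives the nitrotriene F5. Its β-carbon C9 then takes up acetaldehyde under enamine catalysis by the same (S)-configured diarylprolinol silyl ether (Michael addition of an aldehyde to a nitroalkene), which comes back to the route at 7.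

Step 9 (ketalisation). What may go wrong: ketalisation at the hindered C8 carbonyl may be slow, with loss of the C6 silyloxy group by β-elimination or drift of the C10=C1 alkene into conjugation. The fallback carries C8 through the cycloaddition as a silyl ether instead of a ketal. Setting out from 15, NaBH4 (MeOH, −40 °C) gives the C8 alcohol F6 (either C8 epimer serves), and Et3SiOTf with 2,6-lutidine gives the triethylsilyl ether F7. Thermolysis as in step 10 gives the octalin F8, and hydrogenation as in step 11 gives the decalin F9. Buffered HF·pyridine at 0 °C removes only the triethylsilyl group to give the alcohol F10, and Dess–Martin periodinane gives the ketone F11. Acid hydrolysis of the remaining dioxolane as in step 12 comes back to the route at 19.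

Further compounds
F1 | step 10 | allylic alcohol from 16 (CH2OH in place of CO2Me; 6R,9S) | OC/C(C)=C/[C@H](O[Si](C)(C)C(C)(C)C)CC1(OCCO1)[C@@H](CC2OCCO2)/C(C)=C/C=C
F2 | step 10 | enal from F1 (CHO in place of CO2Me; 6R,9S) | O=C/C(C)=C/[C@H](O[Si](C)(C)C(C)(C)C)CC1(OCCO1)[C@@H](CC2OCCO2)/C(C)=C/C=C
F3 | step 10 | C18 aldehyde analogue of octalin 17 | C1COC(O1)C[C@@H]2C3(OCCO3)C[C@@H](O[Si](C)(C)C(C)(C)C)[C@H]4[C@@]2(C)C=CC[C@]4(C)C=O
F4 | step 10 | C18 carboxylic acid analogue of octalin 17 | C1COC(O1)C[C@@H]2C3(OCCO3)C[C@@H](O[Si](C)(C)C(C)(C)C)[C@H]4[C@@]2(C)C=CC[C@]4(C)C(=O)O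
F5 | step 3 | (2E,4E)-4-methyl-2-nitrohepta-2,4,6-triene | [O-][N+](=O)/C(C)=C/C(C)=C/C=C
F6 | step 9 | C8 alcohol from 15 (both C8 epimers) | COC(=O)/C(C)=C/[C@H](O[Si](C)(C)C(C)(C)C)CC(O)[C@@H](CC1OCCO1)/C(C)=C/C=C
F7 | step 9 | C8 triethylsilyl ether of F6 | COC(=O)/C(C)=C/[C@H](O[Si](C)(C)C(C)(C)C)CC(O[Si](CC)(CC)CC)[C@@H](CC1OCCO1)/C(C)=C/C=C
F8 | step 9 | trans-fused octalin from F7 (C8 triethylsilyloxy, C12 dioxolane) | C1COC(O1)C[C@@H]2C(O[Si](CC)(CC)CC)C[C@@H](O[Si](C)(C)C(C)(C)C)[C@H]4[C@@]2(C)C=CC[C@]4(C)C(=O)OC
F9 | step 9 | decalin from F8 (C1–C2 saturated) | C1COC(O1)C[C@@H]2C(O[Si](CC)(CC)CC)C[C@@H](O[Si](C)(C)C(C)(C)C)[C@H]4[C@@]2(C)CCC[C@]4(C)C(=O)OC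
F10 | step 9 | C8 alcohol from F9 | C1COC(O1)C[C@@H]2C(O)C[C@@H](O[Si](C)(C)C(C)(C)C)[C@H]4[C@@]2(C)CCC[C@]4(C)C(=O)OC
F11 | step 9 | C8 ketone with the C12 dioxolane | C1COC(O1)C[C@@H]2C(=O)C[C@@H](O[Si](C)(C)C(C)(C)C)[C@H]4[C@@]2(C)CCC[C@]4(C)C(=O)OC
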